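I began with the charge.

| setting | winter | autumn | flask |
|---|---|---|---|
| electrophile | 0.39 M | 0.39 M | 0.39 M |
| nucleophile | 1.1 M | 1.7 M | 0.780 M |
| remark | run made earlier | run made earlier |  |
| time |  |  | 6.0 min |

| run | time / min | electrophile / % | target / % |
|---|---|---|---|
| winter | 0.833 | 43.0 | 32.7 |
| winter | 2.00 | 20.9 | 28.6 |
| winter | 4.00 | 8.9 | 20.3 |
| winter | 6.00 | 5.0 | 14.1 |
| autumn | 0.500 | 44.5 | 32.8 |
| autumn | 1.00 | 22.7 | 30.8 |
| autumn | 2.50 | 5.4 | 13.8 |
| autumn | 6.00 | 0.5 | 2.1 |

(scatter of a reading: 0.3 percentage points)

* part of the electrophile that has reacted at 6.0 min
* share of the unused nucleophile that is free and not bound as protonated nucleophile, at 6.0 min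

- steps that have been proposed: electrophile + nucleophile <-> acid set free + target; nucleophile + acid set free <-> protonated nucleophile; nucleophile + target -> over-reaction product; electrophile <-> dormant form
- what has gone from electrophile into another species counts as reacted, even if it can come back
- the earlier runs do not show how much of nucleophile is bound; that part of a forecast is a guess

**Dose number.** The autumn run's first reading showed a logarithmic electrophile loss of 0.810. I scaled that by the flask's nucleophile charge times time, over the same product in autumn. This gave N = 4.46, the dose number: my rough estimate of the flask's logarithmic loss if nucleophile never fell, a Damköhler number. The winter run's first reading gave a loss per dose differing by a factor of 1.03.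

**Reading it.** I counted two nucleophile per electrophile, one to react and one to bind acid. The flask held 2.00 per electrophile, so in my reckoning electrophile and nucleophile fell in step. I reckoned the fraction of electrophile left as one over one plus N: 18.3%, down 0.737 of a power of ten. With acid fully bound, I reckoned 31.0% of the unused nucleophile free.

**One number?** It wasn't enough. In the winter run at 6.00 min, electrophile and target together held 19.1%, and the proposed over-reaction step uses further nucleophile. So I held my share loosely.

**The forecast.** It gave 85% reacted and 52% free, a share above mine. It said: “The free share rests on the inferred binding, so it is uncertain.”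

**The result.** The flask gave 87.2% reacted and 22.4% free, with 12.8% electrophile left against my 18.3%.

    electrophile + nucleophile ⇌ acid set free + target (K = 1.54, k = 0.0180 M⁻¹ s⁻¹)
    nucleophile + acid set free ⇌ protonated nucleophile, settled at all times (K = 1100 M⁻¹)
    nucleophile + target → over-reaction product (k = 0.0202 M⁻¹ s⁻¹)
    electrophile ⇌ dormant form (K = 3.70, k = 0.00186 s⁻¹)

The neighbour with 0.23 M of electrophile kept N, having the same nucleophile and time, but held r = 3.39 per electrophile. With spare s = r − 2, the same balance gives left = s/(r·exp(N·s/r) − 2), which is 7.28%. That flask gave 4.97% electrophile left, 95.0% reacted and 58.0% free.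

The runs were generated by integration for an exercise; noise was put on by code.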